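**Assumption:** atoms are labelled along the C15 chain, C1 (alkyne CH) to C15 (ethyl CH3); the target is read as the (3E,6S,7S,9S,10S,12S,13R) isomer, a 2,8-dioxabicyclo[5.2.1]decane.

## Retrosynthetic overview

- The bridging oxolane (C9–O and C10–Br) is closed last, by anodic bromoetherification of the C6 hydroxyl onto the ring Z-alkene of an α,α'-trans oxocene.
- The (E)-enyne side chain and the free C6 hydroxyl come from opening a C5–C6 terminal epoxide, which masks that hydroxyl until then.
- The oxocene (first ring) comes from ring-closing metathesis of a bis-allyl ether; C12–Br comes from Appel inversion of a carbinol set by chelation-controlled allylation.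
- The C7–O–C13 ether comes from SN2 inversion of the triflate of ethyl (S)-2-hydroxybutanoate by a tartrate-derived epoxy alcohol.
- The epoxy alcohol comes from mono-vinylation of (S,S)-diepoxybutane, made in the flask from L-threitol 1,4-dimethanesulfonate (L-tartaric acid pool).

## Route

Step 1
Reactants: 1 L-threitol 1,4-dimethanesulfonate (treosulfan)
Product: 3 (1S)-1-[(2S)-oxiran-2-yl]but-3-en-1-ol, via (2S,2'S)-2,2'-bioxirane 2 (not isolated)
Conditions: NaH (2.1 equiv), THF, 0 °C to rt; then CuI (10 mol%), vinylMgBr (1.0 equiv), −60 to −30 °C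
Reagents that add atoms: vinylmagnesium bromide, C=C[Mg]Br
Why: Base closes both hydroxy-mesylate pairs by intramolecular Williamson displacement at the primary carbons, and one equivalent of vinyl cuprate then opens one terminal CH2 of the C2-symmetric diepoxide (copper-catalysed Grignard epoxide opening), so C6 and C7 come unchanged from 1; the bis-adduct is the expected by-product of this statistical desymmetrisation.

Step 2
Reactants: 4 ethyl (2S)-2-hydroxybutanoate
Product: 5 ethyl (2S)-2-{[(trifluoromethyl)sulfonyl]oxy}butanoate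
Conditions: Tf2O, 2,6-lutidine, CH2Cl2, −78 °C
Reagents that add atoms: trifluoromethanesulfonic anhydride, O=S(=O)(OS(=O)(=O)C(F)(F)F)C(F)(F)F
Why: O-triflation leaves the C–O bond of the stereocentre untouched and gives an SN2-competent leaving group next to the ester.

Step 3
Reactants: 3 (1S)-1-[(2S)-oxiran-2-yl]but-3-en-1-ol, 5 ethyl (2S)-2-{[(trifluoromethyl)sulfonyl]oxy}butanoate
Product: 6 ethyl (2R)-2-{[(1S)-1-[(2S)-oxiran-2-yl]but-3-en-1-yl]oxy}butanoate
Conditions: KN(SiMe3)2, THF, −78 °C; then 5, −78 to −40 °C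
Reagents that add atoms: none
Why: Williamson-type SN2 etherification in which the potassium alkoxide of 3 displaces the α-triflyloxy ester with inversion (2S to 2R, the future C13), the low temperature keeping Payne rearrangement of the epoxy alkoxide and E2 of the triflate slow.

Step 4
Reactants: 6 ethyl (2R)-2-{[(1S)-1-[(2S)-oxiran-2-yl]but-3-en-1-yl]oxy}butanoate
Product: 8 (4R,5R)-5-{[(1S)-1-[(2S)-oxiran-2-yl]but-3-en-1-yl]oxy}hept-1-en-4-ol, via α-alkoxy aldehyde 7 (not isolated)
Conditions: i-Bu2AlH, CH2Cl2, −78 °C; crude aldehyde, MgBr2·OEt2, allylSnBu3, CH2Cl2, −78 to −40 °C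
Reagents that add atoms: allyltributylstannane, C=CC[Sn](CCCC)(CCCC)CCCC
Why: Half-reduction of the α-alkoxy ester stops at the aldehyde through the chelated aluminium hemiacetal, and the Keck allylation runs through the magnesium Cram chelate of carbonyl and α-ether oxygens, so allyl adds anti to the ethyl group and gives the syn (4R,5R) carbinol (future C12) under control of the purchased C13 centre.

Step 5
Reactants: 8 (4R,5R)-5-{[(1S)-1-[(2S)-oxiran-2-yl]but-3-en-1-yl]oxy}hept-1-en-4-ol
Product: 9 (2S)-2-[(1S)-1-{[(3R,4S)-4-bromohept-6-en-3-yl]oxy}but-3-en-1-yl]oxirane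
Conditions: CBr4, PPh3, 2,6-lutidine, CH2Cl2, 0 °C to rt
Reagents that add atoms: carbon tetrabromide, BrC(Br)(Br)Br
Why: Appel reaction in which bromide displaces the alkoxyphosphonium group by SN2 with inversion (R carbinol to S bromide, C12 of the target), under neutral conditions that terminal epoxides tolerate.

Step 6
Reactants: 9 (2S)-2-[(1S)-1-{[(3R,4S)-4-bromohept-6-en-3-yl]oxy}but-3-en-1-yl]oxirane
Product: 10 (2S)-2-[(2S,4Z,7S,8R)-7-bromo-8-ethyl-3,6,7,8-tetrahydro-2H-oxocin-2-yl]oxirane
Conditions: RuCl2(=CHPh)(PCy3)(H2IMes) (second-generation Grubbs catalyst, 5 mol%), CH2Cl2 (3 mM), 40 °C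
Reagents that add atoms: none
Why: Ring-closing metathesis of the two allyl groups gives the eight-membered Z-alkene, helped by the gauche preference of the vicinal O/Br and O/O pairs (Crimmins-type oxocene closure); the masked C6 arm carries no alkene that could close a cyclohexene, and no stereocentre is touched.

Step 7
Reactants: 11 3-(trimethylsilyl)prop-2-ynal
Product: 12 [(3E)-4-iodobut-3-en-1-yn-1-yl]trimethylsilane
Conditions: CrCl2, CHI3, THF, 0 °C
Reagents that add atoms: iodoform, IC(I)I
Why: Takai olefination, in which the gem-dichromium species from iodoform adds to the aldehyde and eliminates to the (E)-vinyl iodide.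

Step 8
Reactants: 10 (2S)-2-[(2S,4Z,7S,8R)-7-bromo-8-ethyl-3,6,7,8-tetrahydro-2H-oxocin-2-yl]oxirane, 12 [(3E)-4-iodobut-3-en-1-yn-1-yl]trimethylsilane
Product: 14 (1S,3E)-1-[(2S,4Z,7S,8R)-7-bromo-8-ethyl-3,6,7,8-tetrahydro-2H-oxocin-2-yl]hex-3-en-5-yn-1-ol, via silyl enyne carbinol 13 (not isolated)
Conditions: 12, t-BuLi (2 equiv), Et2O, −78 °C; BF3·OEt2, then 10, −78 °C; crude, K2CO3, MeOH, rt
Reagents that add atoms: none
Why: Iodine–lithium exchange with retention of alkene geometry gives the (E)-enynyllithium, which opens the BF3-activated terminal epoxide at its CH2 carbon by SN2 (Ganem-type opening, C6 stays S and becomes the free carbinol), and K2CO3/MeOH then cleaves the alkynyl C–Si bond.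

Step 9
Reactants: 14 (1S,3E)-1-[(2S,4Z,7S,8R)-7-bromo-8-ethyl-3,6,7,8-tetrahydro-2H-oxocin-2-yl]hex-3-en-5-yn-1-ol
Product: 15 (1S,3R,4S,6S,7S,9S)-4,6-dibromo-3-ethyl-9-[(2E)-pent-2-en-4-yn-1-yl]-2,8-dioxabicyclo[5.2.1]decane
Conditions: undivided cell, graphite anode, Pt cathode, n-Bu4NBr (1.1 equiv), tetrahydrothiophene (20 mol%), CH2Cl2/(CF3)2CHOH 4:1, constant current, 2.1 F/mol, −10 °C
Reagents that add atoms: tetrabutylammonium bromide, CCCC[N+](CCCC)(CCCC)CCCC.[Br-]
Why: Proposed new method: anodic oxidation of bromide gives Br2, which the sulfide holds as a bromosulfonium bromide (an electrogenerated relative of bromodiethylsulfonium reagents) that passes Br+ reversibly to the most electron-rich alkene, the ring Z-alkene; only the bromonium on the face opposite the C6 carbinol can be trapped by 5-exo attack of that hydroxyl on C9, because the C7 tether reaches one face only, so anti addition sets C9 (S, C–O) and C10 (S, C–Br) and closes the oxolane bridge; the cathode reduces the fluorinated alcohol to H2 and its alkoxide, which takes up the proton, and the fluorinated alcohol hydrogen-bonds bromide so that vicinal dibromide formation and attack on the electron-poor enyne are suppressed; the closest known reaction types are halide-mediated anodic haloetherification and halolactonisation of simple alkenols and the reagent-based bromoetherification of hydroxy oxocenes with bromonium donors.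

## Compound list

1 | L-threitol 1,4-dimethanesulfonate, (2S,3S)-2,3-dihydroxybutane-1,4-diyl dimethanesulfonate | CS(=O)(=O)OC[C@H](O)[C@@H](O)COS(C)(=O)=O | starting material
2 | (2S,2'S)-2,2'-bioxirane | C1O[C@@H]1[C@@H]2CO2 | intermediate
3 | (1S)-1-[(2S)-oxiran-2-yl]but-3-en-1-ol | C=CC[C@H](O)[C@@H]1CO1 | intermediate
4 | ethyl (2S)-2-hydroxybutanoate | CCOC(=O)[C@@H](O)CC | starting material
5 | ethyl (2S)-2-{[(trifluoromethyl)sulfonyl]oxy}butanoate | CCOC(=O)[C@@H](OS(=O)(=O)C(F)(F)F)CC | intermediate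
6 | ethyl (2R)-2-{[(1S)-1-[(2S)-oxiran-2-yl]but-3-en-1-yl]oxy}butanoate | CCOC(=O)[C@H](O[C@@H](CC=C)[C@@H]1CO1)CC | intermediate
7 | (2R)-2-{[(1S)-1-[(2S)-oxiran-2-yl]but-3-en-1-yl]oxy}butanal | O=C[C@H](O[C@@H](CC=C)[C@@H]1CO1)CC | intermediate
8 | (4R,5R)-5-{[(1S)-1-[(2S)-oxiran-2-yl]but-3-en-1-yl]oxy}hept-1-en-4-ol | C=CC[C@@H](O)[C@@H](CC)O[C@@H](CC=C)[C@@H]1CO1 | intermediate
9 | (2S)-2-[(1S)-1-{[(3R,4S)-4-bromohept-6-en-3-yl]oxy}but-3-en-1-yl]oxirane | C=CC[C@H](Br)[C@@H](CC)O[C@@H](CC=C)[C@@H]1CO1 | intermediate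
10 | (2S)-2-[(2S,4Z,7S,8R)-7-bromo-8-ethyl-3,6,7,8-tetrahydro-2H-oxocin-2-yl]oxirane | CC[C@H]1O[C@@H](C/C=C\C[C@@H]1Br)[C@@H]2CO2 | intermediate
11 | 3-(trimethylsilyl)prop-2-ynal | C[Si](C)(C)C#CC=O | starting material
12 | [(3E)-4-iodobut-3-en-1-yn-1-yl]trimethylsilane | C[Si](C)(C)C#C/C=C/I | intermediate
13 | (1S,3E)-1-[(2S,4Z,7S,8R)-7-bromo-8-ethyl-3,6,7,8-tetrahydro-2H-oxocin-2-yl]-6-(trimethylsilyl)hex-3-en-5-yn-1-ol | CC[C@H]1O[C@@H](C/C=C\C[C@@H]1Br)[C@@H](O)C/C=C/C#C[Si](C)(C)C | intermediate
14 | (1S,3E)-1-[(2S,4Z,7S,8R)-7-bromo-8-ethyl-3,6,7,8-tetrahydro-2H-oxocin-2-yl]hex-3-en-5-yn-1-ol | CC[C@H]1O[C@@H](C/C=C\C[C@@H]1Br)[C@@H](O)C/C=C/C#C | intermediate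
15 | (1S,3R,4S,6S,7S,9S)-4,6-dibromo-3-ethyl-9-[(2E)-pent-2-en-4-yn-1-yl]-2,8-dioxabicyclo[5.2.1]decane | C#C/C=C/C[C@@H]1O[C@H]2C[C@@H]1O[C@H](CC)[C@@H](Br)C[C@@H]2Br | target

## Step count and risks

Total step count: 9 (seven in the main line plus two reagent preparations, steps 2 and 7).
Longest linear sequence: 7 (steps 1, 3, 4, 5, 6, 8, 9).

The three steps most likely to fail:

**Step 9 (the proposed electrochemical bromoetherification).** If electrolysis gives vicinal dibromide or touches the enyne, the same ring is closed without current, with a stoichiometric bromonium donor. Starting from 14, 2,4,4,6-tetrabromocyclohexa-2,5-dien-1-one (or N-bromosuccinimide) in CH2Cl2 at −78 to 0 °C delivers Br+ to the ring alkene and the C6 hydroxyl closes the oxolane. This is the known biomimetic bromoetherification of hydroxy oxocenes. The fallback rejoins the route at 15 and makes no compound outside the list (none F0).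

**Step 8 (enynyllithium opening of the epoxide beside a secondary bromide).** If the organolithium attacks the C–Br bond or the exchange fails, the side chain is built stepwise on the ring. Starting from 10, vinylMgBr with catalytic CuI (THF, −40 °C) opens the epoxide to (1S)-1-[(2S,4Z,7S,8R)-7-bromo-8-ethyl-3,6,7,8-tetrahydro-2H-oxocin-2-yl]but-3-en-1-ol F1. Cross-metathesis of F1 with crotonaldehyde (second-generation Grubbs catalyst RuCl2(=CHPh)(PCy3)(H2IMes), CH2Cl2, 40 °C) gives (2E,5S)-5-[(2S,4Z,7S,8R)-7-bromo-8-ethyl-3,6,7,8-tetrahydro-2H-oxocin-2-yl]-5-hydroxypent-2-enal F2. Seyferth–Gilbert homologation of F2 with dimethyl (1-diazo-2-oxopropyl)phosphonate, K2CO3 and MeOH then gives the terminal (E)-enyne, and the route is rejoined at 14.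

**Step 3 (SN2 etherification of an epoxy alkoxide with a secondary triflate).** If Payne rearrangement or elimination of the triflate dominates, the ether is made under neutral conditions by carbenoid O–H insertion. Starting from 3, slow addition of ethyl 2-diazobutanoate to 3 and Rh2(OAc)4 (1 mol%) in CH2Cl2 gives 6 together with its C2 epimer ethyl (2S)-2-{[(1S)-1-[(2S)-oxiran-2-yl]but-3-en-1-yl]oxy}butanoate F3. The two are formed in about 1:1 ratio and are separable diastereomers; F3 can be re-equilibrated with base and recycled. The route continues from 6.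

## Further compounds

F0 | step 9 | none | none
F1 | step 8 | (1S)-1-[(2S,4Z,7S,8R)-7-bromo-8-ethyl-3,6,7,8-tetrahydro-2H-oxocin-2-yl]but-3-en-1-ol | CC[C@H]1O[C@@H](C/C=C\C[C@@H]1Br)[C@@H](O)CC=C
F2 | step 8 | (2E,5S)-5-[(2S,4Z,7S,8R)-7-bromo-8-ethyl-3,6,7,8-tetrahydro-2H-oxocin-2-yl]-5-hydroxypent-2-enal | CC[C@H]1O[C@@H](C/C=C\C[C@@H]1Br)[C@@H](O)C/C=C/C=O
F3 | step 3 | ethyl (2S)-2-{[(1S)-1-[(2S)-oxiran-2-yl]but-3-en-1-yl]oxy}butanoate | CCOC(=O)[C@@H](O[C@@H](CC=C)[C@@H]1CO1)CC
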